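## Retrosynthetic overview

1. The target comes from the macrocyclic (4Z,1(10)Z) β‑hydroxy enone by an Evans–Tishchenko reaction with O‑silyl vanillin, which sets C6 and places the vanillate on O8, followed by desilylation.
2. The enone comes from allylic oxidation of the product of an electrochemical Nozaki–Hiyama–Kishi ring closure (C5–C6 bond). This is the only ring, and it is the last C–C bond made.
3. The open chain comes from copper‑catalysed opening of a C8–C9 epoxide by a C10 alkenylmagnesium reagent (C9–C10 bond), then ester → aldehyde.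
4. The epoxide half comes from (S)‑3‑hydroxy‑γ‑butyrolactone (C8 bought, C7 by trans alkylation). The diene half comes from propyne carbocupration (Z C4=C5) and an iodo‑Wittig olefination (Z C1=C10).

Assumption: the SMILES is read literally, so both ring double bonds are Z and the centres are 6R,7R,8R; atom labels C1–C10 follow germacrane numbering (C8 bears the vanillate, C6 the free OH, C7 the isopropyl group).

## Route

Step 1
Reactants: 1 (S)-3-hydroxy-γ-butyrolactone [(4S)-4-hydroxyoxolan-2-one]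
Product: 3 (3S,4S)-4-hydroxy-3-(propan-2-yl)oxolan-2-one, via dilithium dianion 2 (not isolated)
Conditions: LiN(iPr)2 (2.2 equiv), THF, −78 → −40 °C; 2-iodopropane (4 equiv), DMPU, −40 → −20 °C; AcOH quench
Reagents that add atoms: 2-iodopropane, `CC(C)I`
Why: Fráter–Seebach-type alkylation of the alkoxide–enolate dianion, in which the electrophile attacks C3 of the five-ring enolate anti to the bought C4–OLi group, so C3 (C7 of the target) is set trans by substrate control.

Step 2
Reactants: 3 (3S,4S)-4-hydroxy-3-(propan-2-yl)oxolan-2-one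
Product: 5 ethyl (2S,3S)-4-bromo-3-hydroxy-2-(propan-2-yl)butanoate, via acetoxy bromo acid 4 (not isolated)
Conditions: HBr (33% in AcOH), 50 °C; then EtOH, 50 °C
Reagents that add atoms: hydrogen bromide, `Br`; ethanol, `CCO`
Why: SN2 opening of the protonated lactone at its primary O–CH2 carbon by bromide, then acid-catalysed ethanolysis (Fischer esterification and removal of the transient acetate), with no bond to either stereocentre broken.

Step 3
Reactants: 6 2-(2-bromoethyl)-1,3-dioxolane
Product: 11 (4Z)-5-bromo-4-methylpent-4-enal, via Grignard reagent 7 (not isolated), via alkylcopper 8 (not isolated), via alkenylcopper 9 (not isolated), via bromo acetal 10 (not isolated)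
Conditions: Mg, THF, 25 °C; CuBr·SMe2, Et2O/Me2S, −45 °C; propyne, −25 °C; NBS, −40 → 0 °C; then 2 M HCl, THF, 25 °C
Reagents that add atoms: propyne, `CC#C`; N-bromosuccinimide, `O=C1CCC(=O)N1Br`; water, `O`
Why: Normant carbocupration adds the alkylcopper syn across propyne with copper on the terminal carbon, bromination proceeds with retention so bromine ends cis to the chain (Z), and the acidic work-up hydrolyses the dioxolane.

Step 4
Reactants: 11 (4Z)-5-bromo-4-methylpent-4-enal
Product: 12 (1Z,5Z)-1-bromo-6-iodo-2-methylhepta-1,5-diene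
Conditions: [Ph3PEt]I, n-BuLi, THF, 0 → 25 °C; I2, −78 °C; NaN(SiMe3)2, −20 °C; then 11, −78 → −20 °C
Reagents that add atoms: ethyltriphenylphosphonium iodide, `CC[P+](c1ccccc1)(c1ccccc1)c1ccccc1.[I-]`; iodine, `II`
Why: Wittig olefination with the α-iodo ylide (Stork–Zhao type) runs under kinetic control through the cis-oxaphosphetane and gives the (Z)-2-iodoalk-2-ene with iodine cis to the chain, as needed for C9 cis to C2.

Step 5
Reactants: 5 ethyl (2S,3S)-4-bromo-3-hydroxy-2-(propan-2-yl)butanoate; 12 (1Z,5Z)-1-bromo-6-iodo-2-methylhepta-1,5-diene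
Product: 15 ethyl (2S,3R,5Z,9Z)-10-bromo-3-hydroxy-5,9-dimethyl-2-(propan-2-yl)deca-5,9-dienoate, via epoxy ester 13 (not isolated), via alkenylmagnesium chloride 14 (not isolated)
Conditions: 12, i-PrMgCl·LiCl, THF, 0 → 25 °C, 12 h; separately 5, NaH, THF, 0 °C; combine, CuI (10 mol%), −40 → −10 °C; 1 M HCl quench
Reagents that add atoms: none
Why: iodine–magnesium exchange occurs only at the alkenyl iodide (the alkenyl bromide is inert) with retention of Z geometry, and the copper-catalysed Grignard reagent opens the terminal epoxide at CH2 (SN2), so C7 and C8 are untouched and the ester survives at low temperature.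

Step 6
Reactants: 15 ethyl (2S,3R,5Z,9Z)-10-bromo-3-hydroxy-5,9-dimethyl-2-(propan-2-yl)deca-5,9-dienoate
Product: 16 (2R,3R,5Z,9Z)-10-bromo-5,9-dimethyl-2-(propan-2-yl)deca-5,9-diene-1,3-diol
Conditions: LiBH4, THF/MeOH, 0 → 25 °C
Reagents that add atoms: none
Why: borohydride reduction of the ester, accelerated by the neighbouring alkoxide, while the alkenyl bromide and the alkenes are inert.

Step 7
Reactants: 16 (2R,3R,5Z,9Z)-10-bromo-5,9-dimethyl-2-(propan-2-yl)deca-5,9-diene-1,3-diol
Product: 17 (2S,3R,5Z,9Z)-10-bromo-3-hydroxy-5,9-dimethyl-2-(propan-2-yl)deca-5,9-dienal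
Conditions: TEMPO (10 mol%), PhI(OAc)2 (1.1 equiv), CH2Cl2, 25 °C; used crude at once
Reagents that add atoms: none
Why: oxoammonium (TEMPO) oxidation is selective for the primary over the secondary alcohol and stops at the aldehyde under non-basic conditions, which keeps the α-centre (C7) intact.

Step 8
Reactants: 17 (2S,3R,5Z,9Z)-10-bromo-3-hydroxy-5,9-dimethyl-2-(propan-2-yl)deca-5,9-dienal
Product: 18 (1R,2S,3RS,4Z,8Z)-5,9-dimethyl-2-(propan-2-yl)cyclodeca-4,8-diene-1,3-diol (both C3 epimers; C3 = C6 of the target)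
Conditions: 17 added over 10 h (final 3 mM) to CrCl2 (20 mol%), NiCl2(dme) (5 mol%), Cp2ZrCl2 (2.2 equiv), LiCl, DMF, undivided cell, Al anode, Ni-foam cathode, constant current (about 2.5 F/mol), 25 °C; aqueous work-up
Reagents that add atoms: none
Why: Proposed new method: a ring-closing, chromium-catalytic electroreductive Nozaki–Hiyama–Kishi reaction, in which zerovalent nickel made at the cathode inserts into the Z-alkenyl bromide with retention, the alkenyl group passes to trivalent chromium, the long-lived and weakly basic alkenylchromium adds to the tethered aldehyde (free hydroxyl tolerated), Cp2ZrCl2 strips the chromium alkoxide so that divalent chromium is regenerated at the cathode, and slow addition plus the two Z double bonds favour 10-membered closure over oligomers; the new carbinol centre needs no control because step 9 oxidises it; closest known reaction type: the intermolecular electrochemical NHK coupling of alkenyl bromides with aldehydes and the stoichiometric CrCl2/NiCl2 macrocyclisation.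

Step 9
Reactants: 18 (1R,2S,3RS,4Z,8Z)-5,9-dimethyl-2-(propan-2-yl)cyclodeca-4,8-diene-1,3-diol
Product: 19 (2Z,6Z,9R,10S)-9-hydroxy-3,7-dimethyl-10-(propan-2-yl)cyclodeca-2,6-dien-1-one
Conditions: MnO2 (activated, excess), CH2Cl2, 25 °C
Reagents that add atoms: none
Why: MnO2 oxidises only the allylic alcohol, so both epimers converge on one Z-enone while the C8 hydroxyl is left free.

Step 10
Reactants: 20 vanillin (4-hydroxy-3-methoxybenzaldehyde)
Product: 21 4-[(tert-butyldimethylsilyl)oxy]-3-methoxybenzaldehyde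
Conditions: TBSCl, imidazole, CH2Cl2, 25 °C
Reagents that add atoms: tert-butyldimethylsilyl chloride, `CC(C)(C)[Si](C)(C)Cl`
Why: standard silylation of the phenol, which masks the acidic OH for the samarium step and can later be removed without touching the benzoate.

Step 11
Reactants: 19 (2Z,6Z,9R,10S)-9-hydroxy-3,7-dimethyl-10-(propan-2-yl)cyclodeca-2,6-dien-1-one; 21 4-[(tert-butyldimethylsilyl)oxy]-3-methoxybenzaldehyde
Product: 23 (1R,3Z,7Z,9R,10R)-9-hydroxy-3,7-dimethyl-10-(propan-2-yl)cyclodeca-3,7-dien-1-yl 4-hydroxy-3-methoxybenzoate, via silyl ether 22 (not isolated)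
Conditions: SmI2 (30 mol%, pre-mixed with 21, 4 equiv), THF, −10 °C, dark; then KHF2, MeOH, 25 °C
Reagents that add atoms: none
Why: Evans–Tishchenko reaction, in which the hemiacetal formed from 21 on the C8 hydroxyl is bound with the C6 carbonyl to trivalent samarium and delivers its hydride intramolecularly through a chair six-membered transition state, giving the 1,3-anti (6R) alcohol under control of the bought C8 centre and leaving the aroyl group on O8; KHF2 in methanol then cleaves only the aryl silyl ether.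

## Compound list

```
1 | (4S)-4-hydroxyoxolan-2-one, (S)-3-hydroxy-γ-butyrolactone | O=C1C[C@H](O)CO1 | starting material
2 | dilithium alkoxide–enolate (dianion) of 1 | [Li]OC1=C[C@H](O[Li])CO1 | intermediate
3 | (3S,4S)-4-hydroxy-3-(propan-2-yl)oxolan-2-one (trans) | O=C1[C@@H](C(C)C)[C@H](O)CO1 | intermediate
4 | (2S,3S)-3-acetoxy-4-bromo-2-(propan-2-yl)butanoic acid | OC(=O)[C@@H](C(C)C)[C@H](OC(C)=O)CBr | intermediate
5 | ethyl (2S,3S)-4-bromo-3-hydroxy-2-(propan-2-yl)butanoate | CCOC(=O)[C@@H](C(C)C)[C@H](O)CBr | intermediate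
6 | 2-(2-bromoethyl)-1,3-dioxolane | BrCCC1OCCO1 | starting material
7 | [2-(1,3-dioxolan-2-yl)ethyl]magnesium bromide | Br[Mg]CCC1OCCO1 | intermediate
8 | [2-(1,3-dioxolan-2-yl)ethyl]copper | [Cu]CCC1OCCO1 | intermediate
9 | [(1Z)-4-(1,3-dioxolan-2-yl)-2-methylbut-1-en-1-yl]copper | [Cu]/C=C(C)\CCC1OCCO1 | intermediate
10 | 2-[(3Z)-4-bromo-3-methylbut-3-en-1-yl]-1,3-dioxolane | Br/C=C(C)\CCC1OCCO1 | intermediate
11 | (4Z)-5-bromo-4-methylpent-4-enal | O=CCC/C(C)=C\Br | intermediate
12 | (1Z,5Z)-1-bromo-6-iodo-2-methylhepta-1,5-diene | I/C(C)=C\CC/C(C)=C\Br | intermediate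
13 | ethyl (2S)-3-methyl-2-[(2S)-oxiran-2-yl]butanoate | CCOC(=O)[C@@H](C(C)C)[C@H]1CO1 | intermediate
14 | [(2Z,6Z)-7-bromo-6-methylhepta-2,6-dien-2-yl]magnesium chloride | Cl[Mg]/C(C)=C\CC/C(C)=C\Br | intermediate
15 | ethyl (2S,3R,5Z,9Z)-10-bromo-3-hydroxy-5,9-dimethyl-2-(propan-2-yl)deca-5,9-dienoate | CCOC(=O)[C@@H](C(C)C)[C@H](O)C/C(C)=C\CC/C(C)=C\Br | intermediate
16 | (2R,3R,5Z,9Z)-10-bromo-5,9-dimethyl-2-(propan-2-yl)deca-5,9-diene-1,3-diol | OC[C@@H](C(C)C)[C@H](O)C/C(C)=C\CC/C(C)=C\Br | intermediate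
17 | (2S,3R,5Z,9Z)-10-bromo-3-hydroxy-5,9-dimethyl-2-(propan-2-yl)deca-5,9-dienal | O=C[C@@H](C(C)C)[C@H](O)C/C(C)=C\CC/C(C)=C\Br | intermediate
18 | (1R,2S,3RS,4Z,8Z)-5,9-dimethyl-2-(propan-2-yl)cyclodeca-4,8-diene-1,3-diol (C3 epimers) | O[C@@H]1C/C(C)=C\CC/C(C)=C\C(O)[C@H]1C(C)C | intermediate
19 | (2Z,6Z,9R,10S)-9-hydroxy-3,7-dimethyl-10-(propan-2-yl)cyclodeca-2,6-dien-1-one | O[C@@H]1C/C(C)=C\CC/C(C)=C\C(=O)[C@H]1C(C)C | intermediate
20 | vanillin, 4-hydroxy-3-methoxybenzaldehyde | COc1cc(C=O)ccc1O | starting material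
21 | 4-[(tert-butyldimethylsilyl)oxy]-3-methoxybenzaldehyde | COc1cc(C=O)ccc1O[Si](C)(C)C(C)(C)C | intermediate
22 | (1R,3Z,7Z,9R,10R)-9-hydroxy-3,7-dimethyl-10-(propan-2-yl)cyclodeca-3,7-dien-1-yl 4-[(tert-butyldimethylsilyl)oxy]-3-methoxybenzoate | COc1cc(C(=O)O[C@@H]2C/C(C)=C\CC/C(C)=C\[C@@H](O)[C@H]2C(C)C)ccc1O[Si](C)(C)C(C)(C)C | intermediate
23 | (1R,3Z,7Z,9R,10R)-9-hydroxy-3,7-dimethyl-10-(propan-2-yl)cyclodeca-3,7-dien-1-yl 4-hydroxy-3-methoxybenzoate (CNP0185892.5) | COc1cc(C(=O)O[C@@H]2C/C(C)=C\CC/C(C)=C\[C@@H](O)[C@H]2C(C)C)ccc1O | target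
```

## Step count and risks

Total steps: 11. Longest linear sequence: 8 (steps 3, 4, 5, 6, 7, 8, 9, 11; the branch from 1 through steps 1, 2, 5, 6, 7, 8, 9, 11 is equally long).

The three steps most likely to fail:

**Step 8, the proposed new electrochemical ring closure.** The risks are oligomerisation and poor chromium turnover at high dilution in a reaction not yet run in ring-closing mode. The fallback uses only known chemistry, closes the ring at a different bond, sets out from 5 and rejoins the route at 19. Compound 5 is closed to epoxide 13 (NaH) and opened with isopropenylmagnesium bromide/CuI to ethyl (2S,3R)-3-hydroxy-5-methyl-2-(propan-2-yl)hex-5-enoate F4. LiBH4 gives (2R,3R)-5-methyl-2-(propan-2-yl)hex-5-ene-1,3-diol F5, and TEMPO/PhI(OAc)2 gives (2S,3R)-3-hydroxy-5-methyl-2-(propan-2-yl)hex-5-enal F6. A stoichiometric intermolecular Nozaki–Hiyama–Kishi coupling (CrCl2, NiCl2 cat., DMSO) with (1Z)-1-iodo-2-methylhexa-1,5-diene F7 (from but-3-enylmagnesium bromide, CuBr·SMe2, propyne, then I2) gives (4R,5S,6RS,7Z)-2,8-dimethyl-5-(propan-2-yl)dodeca-1,7,11-triene-4,6-diol F8. MnO2 gives (4R,5S,7Z)-4-hydroxy-2,8-dimethyl-5-(propan-2-yl)dodeca-1,7,11-trien-6-one F9. Ring-closing metathesis (second-generation Hoveyda–Grubbs catalyst, RuCl2(=CH-C6H4-2-OiPr)(1,3-dimesitylimidazolidin-2-ylidene), toluene, 1 mM, 80 °C) then closes C1=C10, expected as the less strained Z isomer, and delivers 19.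

**Step 1, alkylation of the dianion with a secondary iodide.** Elimination of 2-iodopropane is likely to hold the yield down, although the trans selectivity itself is dependable. The fallback sets out from 1 and rejoins at 3. The same dianion 2 is trapped with acetone in a fast aldol addition with the same trans sense, giving (3R,4S)-4-hydroxy-3-(2-hydroxypropan-2-yl)oxolan-2-one F1. The tertiary alcohol is dehydrated with Martin sulfurane to (3S,4S)-4-hydroxy-3-(prop-1-en-2-yl)oxolan-2-one F2 together with its conjugated isomer (4S)-4-hydroxy-3-(propan-2-ylidene)oxolan-2-one F3. Hydrogenation of the mixture with the achiral catalyst [Ir(cod)(PCy3)(py)]PF6 is directed by the C4 hydroxyl, which delivers hydrogen to C3 cis to OH, so both isomers converge on 3.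

**Step 11, the Evans–Tishchenko reaction.** The substrate is a conjugated medium-ring ketone, the aldehyde is electron-rich, and the chair transition state must fit inside the ten-membered ring. The fallback sets out from 19 (and 21) and rejoins at 22. Aldehyde 21 is oxidised (NaClO2, NaH2PO4, 2-methylbut-2-ene) to 4-[(tert-butyldimethylsilyl)oxy]-3-methoxybenzoic acid F10. Steglich esterification of 19 (DCC, DMAP cat., 0 °C) gives (1R,3Z,7Z,10S)-3,7-dimethyl-9-oxo-10-(propan-2-yl)cyclodeca-3,7-dien-1-yl 4-[(tert-butyldimethylsilyl)oxy]-3-methoxybenzoate F11. Luche reduction (NaBH4, CeCl3·7H2O, MeOH, −78 °C) with external hydride gives 22 and its C6 epimer; the facial selectivity is not predictable here and must be measured. The two are separated by chromatography, the unwanted epimer is returned to F11 with MnO2, and 22 is desilylated with KHF2/MeOH as in step 11.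

## Further compounds

```
F1 | step 1 | (3R,4S)-4-hydroxy-3-(2-hydroxypropan-2-yl)oxolan-2-one | O=C1[C@@H](C(C)(C)O)[C@H](O)CO1
F2 | step 1 | (3S,4S)-4-hydroxy-3-(prop-1-en-2-yl)oxolan-2-one | O=C1[C@@H](C(C)=C)[C@H](O)CO1
F3 | step 1 | (4S)-4-hydroxy-3-(propan-2-ylidene)oxolan-2-one | O=C1C(=C(C)C)[C@H](O)CO1
F4 | step 8 | ethyl (2S,3R)-3-hydroxy-5-methyl-2-(propan-2-yl)hex-5-enoate | CCOC(=O)[C@@H](C(C)C)[C@H](O)CC(C)=C
F5 | step 8 | (2R,3R)-5-methyl-2-(propan-2-yl)hex-5-ene-1,3-diol | OC[C@@H](C(C)C)[C@H](O)CC(C)=C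
F6 | step 8 | (2S,3R)-3-hydroxy-5-methyl-2-(propan-2-yl)hex-5-enal | O=C[C@@H](C(C)C)[C@H](O)CC(C)=C
F7 | step 8 | (1Z)-1-iodo-2-methylhexa-1,5-diene | I/C=C(C)\CCC=C
F8 | step 8 | (4R,5S,6RS,7Z)-2,8-dimethyl-5-(propan-2-yl)dodeca-1,7,11-triene-4,6-diol | C=CCC/C(C)=C\C(O)[C@@H](C(C)C)[C@H](O)CC(C)=C
F9 | step 8 | (4R,5S,7Z)-4-hydroxy-2,8-dimethyl-5-(propan-2-yl)dodeca-1,7,11-trien-6-one | C=CCC/C(C)=C\C(=O)[C@@H](C(C)C)[C@H](O)CC(C)=C
F10 | step 11 | 4-[(tert-butyldimethylsilyl)oxy]-3-methoxybenzoic acid | COc1cc(C(O)=O)ccc1O[Si](C)(C)C(C)(C)C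
F11 | step 11 | (1R,3Z,7Z,10S)-3,7-dimethyl-9-oxo-10-(propan-2-yl)cyclodeca-3,7-dien-1-yl 4-[(tert-butyldimethylsilyl)oxy]-3-methoxybenzoate | COc1cc(C(=O)O[C@@H]2C/C(C)=C\CC/C(C)=C\C(=O)[C@H]2C(C)C)ccc1O[Si](C)(C)C(C)(C)C
```
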